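**Plan**

- Retrosynthesis cuts one bond of the biflavonoid, the biaryl bond between C6 of the naringenin ring A and C6' of the luteolin ring B, giving unprotected (R)-naringenin and commercial luteolin.
- The feature that allows this: C6' is para to the C3' oxygen of the ring B catechol, so it is the β-carbon of the 3',4'-ortho-quinone. C6 is the carbon between the 5- and 7-hydroxyls of a phloroglucinol-type ring. Electrophile and nucleophile are therefore innate, and catechol oxidation followed by conjugate addition forms the bond without halide, boron or protecting group.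
- (R)-Naringenin is cut at C2–aryl (asymmetric 1,4-addition of an arylboronic acid to a 5,7-dioxygenated chromone). The chromone ring C is cut back to phloroacetophenone through an enaminone.
- Forward order: benzylation, closure of ring C, C2–aryl bond with the stereocenter, debenzylation, then the oxidative union with luteolin as the last step.
- Stereochemistry: the only stereocenter, C2 (R), is set by the chiral bisphosphine–rhodium catalyst and is kept because every later step is neutral (hydrogenolysis; coupling at pH 7 and 0 °C).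

Key step: step 5

Remark: C2 is read as R from the SMILES; the biaryl axis (ortho groups OH, OH, chromonyl, H) is taken as not configurationally fixed, so no atropisomer is specified.

**Route**

Step 1
Reactants: 1 2',4',6'-trihydroxyacetophenone
Product: 2 1-[2,4-bis(benzyloxy)-6-hydroxyphenyl]ethan-1-one
Conditions: BnBr (2.1 equiv), K2CO3 (2.2 equiv), DMF, rt
Reagents that add atoms: benzyl bromide, BrCc1ccccc1
Why: Williamson etherification in which the para hydroxyl and one ortho hydroxyl are alkylated, while the remaining ortho hydroxyl, hydrogen-bonded to the acetyl carbonyl, is the least nucleophilic and should stay free.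

Step 2
Reactants: 2 1-[2,4-bis(benzyloxy)-6-hydroxyphenyl]ethan-1-one
Product: 4 5,7-bis(benzyloxy)-4H-chromen-4-one, via enaminone 3 (not isolated)
Conditions: DMF-DMA (3 equiv), toluene, 100 °C; then conc. HCl, CH2Cl2, 40 °C
Reagents that add atoms: N,N-dimethylformamide dimethyl acetal, COC(OC)N(C)C
Why: Enaminone route to chromones, in which the methyl ketone condenses with the amide acetal and acid then triggers addition of the free phenol to the enaminone carbon with loss of dimethylamine, closing ring C.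

Step 3
Reactants: 4 5,7-bis(benzyloxy)-4H-chromen-4-one; 5 [4-(benzyloxy)phenyl]boronic acid
Product: 6 (2R)-5,7-bis(benzyloxy)-2-[4-(benzyloxy)phenyl]-2,3-dihydro-4H-chromen-4-one
Conditions: 5 (3 equiv), [Rh(OH)(cod)]2 (2.5 mol %, cod = 1,5-cyclooctadiene), (R)-MeO-F12-BIPHEP (5.5 mol %), toluene–H2O (10:1), 40 °C
Reagents that add atoms: none
Why: Rhodium-catalyzed asymmetric 1,4-addition of an arylboronic acid to a chromone (Hayashi–Miyaura reaction), in which the aryl–rhodium species bearing the (R)-bisphosphine inserts C2=C3 on one enantioface and sets C2 (R expected by analogy with (S)-biaryl bisphosphines giving (S)-3-arylcycloalkanones, the antipodal ligand being used if the sense is opposite), while the electron-poor ligand allows a temperature low enough that ring opening of the product should not erode the ee.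

Step 4
Reactants: 6 (2R)-5,7-bis(benzyloxy)-2-[4-(benzyloxy)phenyl]-2,3-dihydro-4H-chromen-4-one
Product: 7 (2R)-5,7-dihydroxy-2-(4-hydroxyphenyl)-2,3-dihydro-4H-chromen-4-one, (R)-naringenin
Conditions: H2 (1 atm), 10% Pd/C, EtOAc–MeOH (1:1), rt
Reagents that add atoms: none
Why: Catalytic hydrogenolysis of the three aryl benzyl ethers under neutral conditions, which should leave C2 untouched because neither base nor acid is present to open ring C.

Step 5
Reactants: 7 (R)-naringenin; 8 luteolin, 2-(3,4-dihydroxyphenyl)-5,7-dihydroxy-4H-chromen-4-one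
Product: 10 (2R)-6-[2-(5,7-dihydroxy-4-oxo-4H-chromen-2-yl)-4,5-dihydroxyphenyl]-5,7-dihydroxy-2-(4-hydroxyphenyl)-2,3-dihydro-4H-chromen-4-one, via luteolin ortho-quinone 9 (not isolated)
Conditions: 8, NaIO4 (0.95 equiv), acetone–H2O (1:1), 0 °C, 5 min; then dropwise into 7 (2.5 equiv) in acetone–0.2 M sodium phosphate buffer (pH 7.0), 0 °C; acidify to pH 4, EtOAc
Reagents that add atoms: none
Why: Periodate oxidizes the ring B catechol of 8 (the only catechol present) to the 3',4'-ortho-quinone 9, in which C6' is the β-carbon of the C4'=O enone; the 7-phenoxide of 7, partly formed at pH 7, adds through C6 in a conjugate addition, and tautomerization of the resulting cyclohexadienone–enol pair restores both aromatic rings and returns the catechol. The closest known reaction type is the biomimetic oxidative coupling of flavonoid catechols with 5,7-dihydroxyflavonoid A rings, as in the formation of dehydrodicatechins and biluteolins. No ring is closed and no stereocenter is created; C2 of 7 is not involved and should keep its R configuration because pH 7 and 0 °C lie below the conditions for retro-oxa-Michael ring opening. On the quinone, carbon nucleophiles prefer the 1,4-position C6' over C2' (flanked by the chromone and C3'=O) and over C5' (the 1,6-position). On 7, C6 must win over C8, and this rests on its position between the chelated 5-hydroxyl and the 7-phenoxide, the site favoured in C-alkylations of 5,7-dihydroxyflavanones. Slow inverse addition of 9 to excess 7 should keep ring A of luteolin from competing and limit re-oxidation of the product, and unreacted 7 is recovered.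

**Compound list**

1 | 2',4',6'-trihydroxyacetophenone | CC(=O)c1c(O)cc(O)cc1O | starting material
2 | 1-[2,4-bis(benzyloxy)-6-hydroxyphenyl]ethan-1-one | CC(=O)c1c(O)cc(OCc2ccccc2)cc1OCc1ccccc1 | intermediate
3 | (E)-1-[2,4-bis(benzyloxy)-6-hydroxyphenyl]-3-(dimethylamino)prop-2-en-1-one | CN(C)/C=C/C(=O)c1c(O)cc(OCc2ccccc2)cc1OCc1ccccc1 | intermediate
4 | 5,7-bis(benzyloxy)-4H-chromen-4-one | O=c1ccoc2cc(OCc3ccccc3)cc(OCc3ccccc3)c12 | intermediate
5 | [4-(benzyloxy)phenyl]boronic acid | OB(O)c1ccc(OCc2ccccc2)cc1 | starting material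
6 | (2R)-5,7-bis(benzyloxy)-2-[4-(benzyloxy)phenyl]-2,3-dihydro-4H-chromen-4-one | O=C1C[C@H](c2ccc(OCc3ccccc3)cc2)Oc2cc(OCc3ccccc3)cc(OCc3ccccc3)c21 | intermediate
7 | (2R)-5,7-dihydroxy-2-(4-hydroxyphenyl)-2,3-dihydro-4H-chromen-4-one, (R)-naringenin | O=C1C[C@H](c2ccc(O)cc2)Oc2cc(O)cc(O)c21 | intermediate
8 | luteolin, 2-(3,4-dihydroxyphenyl)-5,7-dihydroxy-4H-chromen-4-one | O=c1cc(-c2ccc(O)c(O)c2)oc2cc(O)cc(O)c12 | starting material
9 | luteolin 3',4'-quinone, 2-(3,4-dioxocyclohexa-1,5-dien-1-yl)-5,7-dihydroxy-4H-chromen-4-one | O=C1C(=O)C=CC(=C1)c1cc(=O)c2c(O)cc(O)cc2o1 | intermediate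
10 | (2R)-6-[2-(5,7-dihydroxy-4-oxo-4H-chromen-2-yl)-4,5-dihydroxyphenyl]-5,7-dihydroxy-2-(4-hydroxyphenyl)-2,3-dihydro-4H-chromen-4-one | O=C1C[C@H](c2ccc(O)cc2)Oc2cc(O)c(-c3cc(O)c(O)cc3-c3cc(=O)c4c(O)cc(O)cc4o3)c(O)c21 | target

**Summary**

Total step count: 5. Longest linear sequence: 5 steps (1 → 2 → 4 → 6 → 7 → 10); luteolin 8 enters in the last step.

**Steps most likely to fail**

Step 5. The union may suffer from poor site selectivity on ring A of 7 (bond formation through C8 instead of C6), from self-coupling through ring A of the oxidized luteolin, or from re-oxidation of the product catechol followed by further coupling. The fallback makes the biaryl bond by Suzuki–Miyaura coupling before the stereocenter exists; it sets out from 4 and 2 and comes back at 10.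
- BCl3 (CH2Cl2, −78 °C) should cleave only the peri 5-O-benzyl group of 4 to give 7-(benzyloxy)-5-hydroxy-4H-chromen-4-one F1.
- Benzyltrimethylammonium dichloroiodate with CaCO3 (CH2Cl2–MeOH, rt) should iodinate ortho to the free hydroxyl to give 7-(benzyloxy)-5-hydroxy-6-iodo-4H-chromen-4-one F2.
- In parallel, bromination of commercial 3,4-bis(benzyloxy)benzaldehyde (Br2, NaOAc, AcOH) should give 4,5-bis(benzyloxy)-2-bromobenzaldehyde F3.
- Claisen–Schmidt condensation of F3 with 2 (KOH, EtOH–THF, rt) should give (E)-1-[2,4-bis(benzyloxy)-6-hydroxyphenyl]-3-[4,5-bis(benzyloxy)-2-bromophenyl]prop-2-en-1-one F4.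
- Oxidative cyclization (I2 cat., DMSO, 120 °C) should give 5,7-bis(benzyloxy)-2-[4,5-bis(benzyloxy)-2-bromophenyl]-4H-chromen-4-one F5.
- Miyaura borylation (B2pin2, PdCl2(dppf), KOAc, 1,4-dioxane, 90 °C) should give 5,7-bis(benzyloxy)-2-[4,5-bis(benzyloxy)-2-(4,4,5,5-tetramethyl-1,3,2-dioxaborolan-2-yl)phenyl]-4H-chromen-4-one F6.
- Coupling of F2 with F6 (Pd(OAc)2, SPhos, K3PO4, toluene–H2O, 80 °C) should give 7-(benzyloxy)-6-{4,5-bis(benzyloxy)-2-[5,7-bis(benzyloxy)-4-oxo-4H-chromen-2-yl]phenyl}-5-hydroxy-4H-chromen-4-one F7, with the regiochemistry fixed by the iodide.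
- The asymmetric 1,4-addition of step 3 with 5 should take place only at the 2-unsubstituted chromone ring, the 2-aryl chromone being inert, to give (2R)-7-(benzyloxy)-6-{4,5-bis(benzyloxy)-2-[5,7-bis(benzyloxy)-4-oxo-4H-chromen-2-yl]phenyl}-2-[4-(benzyloxy)phenyl]-5-hydroxy-2,3-dihydro-4H-chromen-4-one F8.
- Hydrogenolysis as in step 4 should then give 10.

Step 3. Insertion into the electron-rich 5,7-dialkoxychromone may be sluggish, with competing protodeboronation of 5, and reversible ring opening may erode the ee. The fallback replaces asymmetric catalysis by a racemic synthesis and resolution; it sets out from 2 and comes back at 6.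
- Claisen–Schmidt condensation of 2 with commercial 4-(benzyloxy)benzaldehyde (KOH, EtOH, rt) should give (E)-1-[2,4-bis(benzyloxy)-6-hydroxyphenyl]-3-[4-(benzyloxy)phenyl]prop-2-en-1-one F9.
- NaOAc in refluxing EtOH should close it by oxa-Michael addition to racemic 5,7-bis(benzyloxy)-2-[4-(benzyloxy)phenyl]-2,3-dihydro-4H-chromen-4-one F10.
- Preparative chromatography on a chiral stationary phase should deliver 6. The unwanted (2S)-5,7-bis(benzyloxy)-2-[4-(benzyloxy)phenyl]-2,3-dihydro-4H-chromen-4-one F11 would be returned to F10 by base-induced ring opening and re-closure and resolved again, so the material converges on 6.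

Step 4. Hydrogenation may go too far, by hydrogenolysis of the benzylic C2–O1 bond (opening of ring C) or by reduction of the C4 ketone. The fallback replaces hydrogenolysis by Lewis-acid dealkylation: BCl3 with pentamethylbenzene as cation scavenger (CH2Cl2, −78 °C) should take 6 directly to 7 without a reducing agent. It sets out from 6, comes back at 7 and makes no new compound.

**Further compounds**

F1 | step 5 | 7-(benzyloxy)-5-hydroxy-4H-chromen-4-one | O=c1ccoc2cc(OCc3ccccc3)cc(O)c12
F2 | step 5 | 7-(benzyloxy)-5-hydroxy-6-iodo-4H-chromen-4-one | O=c1ccoc2cc(OCc3ccccc3)c(I)c(O)c12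
F3 | step 5 | 4,5-bis(benzyloxy)-2-bromobenzaldehyde | O=Cc1cc(OCc2ccccc2)c(OCc2ccccc2)cc1Br
F4 | step 5 | (E)-1-[2,4-bis(benzyloxy)-6-hydroxyphenyl]-3-[4,5-bis(benzyloxy)-2-bromophenyl]prop-2-en-1-one | O=C(/C=C/c1cc(OCc2ccccc2)c(OCc2ccccc2)cc1Br)c1c(O)cc(OCc2ccccc2)cc1OCc1ccccc1
F5 | step 5 | 5,7-bis(benzyloxy)-2-[4,5-bis(benzyloxy)-2-bromophenyl]-4H-chromen-4-one | O=c1cc(-c2cc(OCc3ccccc3)c(OCc3ccccc3)cc2Br)oc2cc(OCc3ccccc3)cc(OCc3ccccc3)c12
F6 | step 5 | 5,7-bis(benzyloxy)-2-[4,5-bis(benzyloxy)-2-(4,4,5,5-tetramethyl-1,3,2-dioxaborolan-2-yl)phenyl]-4H-chromen-4-one | O=c1cc(-c2cc(OCc3ccccc3)c(OCc3ccccc3)cc2B4OC(C)(C)C(C)(C)O4)oc2cc(OCc3ccccc3)cc(OCc3ccccc3)c12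
F7 | step 5 | 7-(benzyloxy)-6-{4,5-bis(benzyloxy)-2-[5,7-bis(benzyloxy)-4-oxo-4H-chromen-2-yl]phenyl}-5-hydroxy-4H-chromen-4-one | O=c1ccoc2cc(OCc3ccccc3)c(-c3cc(OCc4ccccc4)c(OCc4ccccc4)cc3-c3cc(=O)c4c(OCc5ccccc5)cc(OCc5ccccc5)cc4o3)c(O)c12
F8 | step 5 | (2R)-7-(benzyloxy)-6-{4,5-bis(benzyloxy)-2-[5,7-bis(benzyloxy)-4-oxo-4H-chromen-2-yl]phenyl}-2-[4-(benzyloxy)phenyl]-5-hydroxy-2,3-dihydro-4H-chromen-4-one | O=C1C[C@H](c2ccc(OCc3ccccc3)cc2)Oc2cc(OCc3ccccc3)c(-c3cc(OCc4ccccc4)c(OCc4ccccc4)cc3-c3cc(=O)c4c(OCc5ccccc5)cc(OCc5ccccc5)cc4o3)c(O)c21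
F9 | step 3 | (E)-1-[2,4-bis(benzyloxy)-6-hydroxyphenyl]-3-[4-(benzyloxy)phenyl]prop-2-en-1-one | O=C(/C=C/c1ccc(OCc2ccccc2)cc1)c1c(O)cc(OCc2ccccc2)cc1OCc1ccccc1
F10 | step 3 | racemic 5,7-bis(benzyloxy)-2-[4-(benzyloxy)phenyl]-2,3-dihydro-4H-chromen-4-one | O=C1CC(c2ccc(OCc3ccccc3)cc2)Oc2cc(OCc3ccccc3)cc(OCc3ccccc3)c21
F11 | step 3 | (2S)-5,7-bis(benzyloxy)-2-[4-(benzyloxy)phenyl]-2,3-dihydro-4H-chromen-4-one | O=C1C[C@@H](c2ccc(OCc3ccccc3)cc2)Oc2cc(OCc3ccccc3)cc(OCc3ccccc3)c21
F0 | step 4 | none | none
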